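## Analysis of the target

The target (19) is a flavone: a 4H-chromen-4-one, made of benzo ring A fused to pyranone ring C, with a 2,3,4,5-tetramethoxyphenyl group (ring B) on C2. Ring A carries a hydroxyl at C5, hydrogen at C6 and methoxy groups at C7 and C8. Ring B is fully substituted except for C6'. There is no stereocentre, so the whole problem is regiochemical: seven oxygen substituents on two rings, only one of them a free hydroxyl. That 5-hydroxyl is hydrogen-bonded to the C4 carbonyl, which makes it a weaker acid and nucleophile than an ordinary phenol and lets it be told apart from any other hydroxyl. The sensitive points are the pyranone ring (opened by hot alkali, and by strong acid with reclosure that can exchange C6 and C8), the crowded methyl ethers (cleaved by strong Lewis acids) and any 5,8-dioxygenated ring A with a free quinol (easily oxidised to the quinone). The difficulty is ring A, where four neighbouring positions each need a different substituent, a pattern that symmetrical phloroglucinol building blocks do not distinguish. The strategy rests on the C5(OH)–C6(H)–C7(OMe) array. It is a resorcinol monomethyl ether attached to the C4a=C8a bond, which is what a ketene carbon and a methoxy-substituted alkyne deliver onto a double bond, and C4a=C8a can be the C3=C2 bond of a preformed 2-aryl-4-pyranone.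

## Retrosynthetic reasoning

19 to 18. The C8 methyl ether is cut first. The last step then only has to alkylate the free 8-hydroxyl of quinol 18 while the chelated 5-hydroxyl stays out of the reaction, so no protecting group is needed.

18 to 16. The C8–O bond is cut next. C8 is para to the 5-hydroxyl, so phenol 16 can be hydroxylated there by an Elbs oxidation through aryl sulfate 17. The oxygen is put in after ring A is built because C8 derives from a diazo carbon, which cannot carry an oxygen substituent. Ring B has no phenol and should stay untouched.

16 to 9 and 12. Ring A is taken apart at C5–C6, C7–C8 and C4a–C5, and the C8–C8a bond is traced back to a 1,2-shift. This leaves the pyranonyl diazo ketone 9 and methoxyacetylene 12. Cutting here, and not at the pyranone ring as in classical flavone syntheses, means that the acyl carbon of 9 becomes C5 with its hydroxyl already free and chelated, 12 supplies C6 and C7 with the methoxy group in place, and the finished ring C with ring B attached is carried in unchanged. The forward reaction has to pass through ketene 13, cyclobutenone 14 and dienylketene 15, and close onto C3 of the pyranone.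

12 to 10. The ynol ether is volatile and is made fresh by double elimination from chloro acetal 10.

9 to 7. The bond between the acyl carbon and the diazo carbon is cut. Acid 7, activated as chloride 8, acylates a diazoalkane.

7 to 3 and 4. The pyranone is opened at the ring O–C bond and at the bond between the carboxyl-bearing carbon and its neighbour. This gives the 1,3,5-tricarbonyl chain of 5, which is diketone 3 acylated at its methyl group by oxalate 4. Ester 6 lies between 5 and 7.

3 to 2 to 1. The diketone is cut between C2 and C3 (Claisen condensation of ketone 2 with an acetate ester), and 2 is cut at the aryl–acyl bond. Arene 1 has two equivalent open positions, so its acetylation has no regiochemical question.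

## Alternatives that were turned down

Alternative 1: Ring A is disconnected at C4a–C5 only, as a biomimetic Claisen closure. In the forward step Mg(OMe)2 in methanol opens the lactone of the cinnamoylmethyl pyrone A1, and the methylene between the two ketones attacks the new ester carbonyl to give the chalcone A2. A2 would then be cyclised oxidatively to compound 16 and finished as in the chosen route.
- For: the chemistry is thermal and mild and needs no diazo compound and no lamp. The C7 methoxy group is already in the pyrone, and the two hydroxyls of A2 are equivalent, so the later ring C closure has no regiochemical issue. On precedent for the ring-forming event it is stronger than the chosen route.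
- Against: making A1 means acylating a pyrone methyl carbanion with a cinnamoyl donor, where conjugate addition competes. The opened chain can also close in the aldol sense, and the enone is exposed to methoxide throughout. The key step forms one bond where the chosen one forms three. It ends at the chalcone oxidation level, so three steps follow it instead of two.
- Comparison: the chosen strategy gives up the safer precedent. In return it delivers ring A fused to a finished ring C, with the 5-hydroxyl free and no base-sensitive enone carried along.

Alternative 2: Ring B is disconnected at C1'–C2' and built from dimethyl squarate A3. Heating the 4-hydroxy-4-alkenylcyclobutenone A4 opens the four-membered ring to a dienylketene, which closes by six-electron electrocyclisation to the hydroquinone A5. Double O-methylation and chelation-controlled removal of the C5 methyl would then give 19.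
- For: the ring expansion is thermal, has no regiochemical ambiguity and is more dependable than the key step chosen here.
- Against: it spends the key step on ring B, which can be bought as arene 1 and attached in one acylation. A4 needs a vinyl-metal reagent that already carries the electrophilic chromone, or else a reordered and longer sequence. Ring A must be brought in with all three oxygens as methyl ethers and one of them removed at the end.
- Comparison: it is the more reliable pericyclic step, but it is aimed at the easy ring. The chosen strategy is aimed at ring A, where the difficulty lies.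

Alternative 3: Ring C is disconnected at C8a–O1, C4a–C4 and O1–C2. CsF releases the aryne A7 from the silyl triflate A6. A7 inserts into the carboxyl C–O bond of the arylpropiolic acid A8, and the resulting phenoxide adds to the ynone to give the 5,7-dimethoxyflavone A9.
- For: it is the most convergent of the four plans. It forms three bonds in one mild step, and the 3-methoxy group of A7 steers the oxygen nucleophile to the correct aryne carbon. On convergence and on step count up to the flavone it is at least as good as the chosen route.
- Against: A6 takes several steps to prepare. The free acid can quench the aryl anion by proton transfer, which stops at a simple aryl ester. The phenoxide can close in the five-membered mode instead of the six-membered one. A9 has the C5 oxygen methylated and no C8 oxygen, so demethylation to 16 is needed before the same two closing steps, three steps in all.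
- Comparison: the chosen strategy is less convergent, but it sets the C5 hydroxyl free and the C7 methoxy in place in the same step that makes ring A, with no demethylation.

Key step: step 6

Assumption: 1, 4 and 10 are taken as purchasable, and 12 is made fresh because it boils near room temperature. The target has no stereocentre, and the one stereogenic carbon on the way (in 14) is transient and racemic.

## Route

Step 1
Reactants: 1 1,2,3,4-tetramethoxybenzene
Product: 2 1-(2,3,4,5-tetramethoxyphenyl)ethan-1-one
Conditions: Ac2O, Sc(O3SCF3)3 (10 mol %), MeNO2, 50 °C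
Reagents that add atoms: acetic anhydride, CC(=O)OC(C)=O
Why: Friedel–Crafts acylation under metal triflate catalysis; the two open positions of 1 are equivalent and the acetyl group deactivates the ring against a second acylation. Leaving out AlCl3 should spare the crowded methyl ether ortho to the new ketone.

Step 2
Reactants: 2 1-(2,3,4,5-tetramethoxyphenyl)ethan-1-one
Product: 3 1-(2,3,4,5-tetramethoxyphenyl)butane-1,3-dione
Conditions: NaH, EtOAc, THF, reflux; then aq. HCl
Reagents that add atoms: ethyl acetate, CCOC(C)=O
Why: Crossed Claisen condensation of the methyl ketone enolate with ethyl acetate, driven to completion by deprotonation of the 1,3-diketone formed.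

Step 3
Reactants: 3 1-(2,3,4,5-tetramethoxyphenyl)butane-1,3-dione; 4 diethyl oxalate
Product: 7 4-oxo-6-(2,3,4,5-tetramethoxyphenyl)-4H-pyran-2-carboxylic acid, via triketo ester 5 (not isolated), via pyranone ethyl ester 6 (not isolated)
Conditions: NaOEt (2.2 equiv), EtOH, 0 °C to rt; then conc. HCl, AcOH, reflux
Reagents that add atoms: water, O
Why: Claisen condensation at the terminal methyl group of the diketone, then acid cyclodehydration of the 1,3,5-tricarbonyl chain to the 4-pyranone and acid hydrolysis of the ester, the sequence by which chelidonic and comanic acids are made. Aryl methyl ethers should withstand HCl, which is not nucleophilic enough to cleave them.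

Step 4
Reactants: 7 4-oxo-6-(2,3,4,5-tetramethoxyphenyl)-4H-pyran-2-carboxylic acid
Product: 9 2-(2-diazoacetyl)-6-(2,3,4,5-tetramethoxyphenyl)-4H-pyran-4-one, via acid chloride 8 (not isolated)
Conditions: (COCl)2, cat. DMF, CH2Cl2, 0 °C to rt, evaporate; then CH2N2 (3 equiv), Et2O–THF, 0 °C
Reagents that add atoms: diazomethane, C=[N+]=[N-]
Why: Acid chloride formation and acylation of diazomethane, the first stage of an Arndt–Eistert sequence; the chloride has no alpha hydrogen, so it cannot form a ketene, and the extra diazomethane consumes the HCl.

Step 5
Reactants: 10 chloroacetaldehyde dimethyl acetal (2-chloro-1,1-dimethoxyethane)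
Product: 12 methoxyacetylene, via sodium methoxyethynide 11 (not isolated)
Conditions: NaNH2 (3 equiv), liq. NH3, −33 °C; then cold aq. NaCl, distil (bp near 23 °C) into cold ClCH2CH2Cl
Reagents that add atoms: none
Why: Two successive base-induced eliminations (methanol, then HCl) give the ynol ether, which is held as its sodium acetylide until the aqueous quench; this is the standard preparation of the lower alkoxyacetylenes.

Step 6
Reactants: 9 2-(2-diazoacetyl)-6-(2,3,4,5-tetramethoxyphenyl)-4H-pyran-4-one; 12 methoxyacetylene
Product: 16 5-hydroxy-7-methoxy-2-(2,3,4,5-tetramethoxyphenyl)-4H-chromen-4-one, via pyranonylketene 13 (not isolated), via cyclobutenone 14 (not isolated), via dienylketene 15 (not isolated)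
Conditions: 12 (4 equiv), ClCH2CH2Cl, hν (365 nm, Pyrex), 10 °C, sealed vessel; then 80 °C
Reagents that add atoms: none
Why: Proposed new method: a Danheiser benzannulation in its photochemical Wolff form, established for aryl, furyl, thienyl, pyrrolyl and indolyl diazomethyl ketones, is asked here to accept a 4-pyranon-2-yl diazomethyl ketone, whose C2=C3 bond has not yet served as the ene component. Light expels N2 from 9 and the pyranonyl group shifts to the carbene carbon, so the former diazo carbon becomes C8 bonded to C8a and the former acyl carbon becomes the ketene carbon of 13. The electrophilic ketene carbon bonds to the nucleophilic CH terminus of 12 and the ketene CH carbon to the methoxy-bearing carbon in a [2+2] cycloaddition, which gives 14 with C5–C6 and C7–C8 in place. Reversible four-electron electrocyclic opening of 14 gives 15, of which only the isomer with the pyranonyl group cis to the ketene chain can close; six-electron disrotatory electrocyclisation then joins the ketene carbon to pyranone C3 (C4a–C5), closing ring A as a six-membered carbocycle, and enolisation of the 4a-H dienone, whose hydrogen lies between two carbonyls, gives the phenol. The closure is polarity-matched, since C3 is the nucleophilic carbon of a 4-pyranone and the ketene carbon is electrophilic, and the pyranone has less aromatic stabilisation to give up than the furans and thiophenes known to take part. No stereocentre survives, because the sp3 carbons of 14 and of the dienone are both flattened on the way to 16. The regiochemistry is built in: the polarisation of the ynol ether puts methoxy at C7 and hydrogen at C6, and C3 is the only ring carbon next to the ketene-bearing C2, so ring A can only fuse across C4a–C8a. Irradiation at 365 nm is chosen to excite the diazo ketone while staying away from the short-wavelength bands at which 4-pyranones rearrange.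

Step 7
Reactants: 16 5-hydroxy-7-methoxy-2-(2,3,4,5-tetramethoxyphenyl)-4H-chromen-4-one
Product: 18 5,8-dihydroxy-7-methoxy-2-(2,3,4,5-tetramethoxyphenyl)-4H-chromen-4-one, via aryl sulfate 17 (not isolated)
Conditions: K2S2O8, aq. KOH, pyridine, 10–20 °C; then HCl, Na2SO3, 80 °C
Reagents that add atoms: potassium peroxodisulfate, [K+].[K+].[O-]S(=O)(=O)OOS(=O)(=O)[O-]
Why: Elbs persulfate oxidation: the phenoxide of 16 attacks the peroxide oxygen through its para carbon C8 (C6, ortho, is used only when para is blocked), and acid hydrolysis of the sulfate ester with S–O cleavage frees the quinol. Ring B has no phenol and should not react; Na2SO3 guards the quinol against air oxidation.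

Step 8
Reactants: 18 5,8-dihydroxy-7-methoxy-2-(2,3,4,5-tetramethoxyphenyl)-4H-chromen-4-one
Product: 19 5-hydroxy-7,8-dimethoxy-2-(2,3,4,5-tetramethoxyphenyl)-4H-chromen-4-one
Conditions: Me2SO4 (1.05 equiv), K2CO3, acetone, reflux, N2
Reagents that add atoms: dimethyl sulfate, COS(=O)(=O)OC
Why: Chelation-controlled O-methylation of Williamson type: the 5-hydroxyl is tied to the C4 carbonyl by a hydrogen bond and is the weaker acid and nucleophile, so one equivalent of the sulfate should alkylate only the 8-phenoxide.

## Compound list

1 | 1,2,3,4-tetramethoxybenzene | COc1ccc(OC)c(OC)c1OC | starting material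
2 | 1-(2,3,4,5-tetramethoxyphenyl)ethan-1-one | CC(=O)c1cc(OC)c(OC)c(OC)c1OC | intermediate
3 | 1-(2,3,4,5-tetramethoxyphenyl)butane-1,3-dione | CC(=O)CC(=O)c1cc(OC)c(OC)c(OC)c1OC | intermediate
4 | diethyl oxalate | CCOC(=O)C(=O)OCC | starting material
5 | ethyl 2,4,6-trioxo-6-(2,3,4,5-tetramethoxyphenyl)hexanoate | CCOC(=O)C(=O)CC(=O)CC(=O)c1cc(OC)c(OC)c(OC)c1OC | intermediate
6 | ethyl 4-oxo-6-(2,3,4,5-tetramethoxyphenyl)-4H-pyran-2-carboxylate | CCOC(=O)c1cc(=O)cc(-c2cc(OC)c(OC)c(OC)c2OC)o1 | intermediate
7 | 4-oxo-6-(2,3,4,5-tetramethoxyphenyl)-4H-pyran-2-carboxylic acid | OC(=O)c1cc(=O)cc(-c2cc(OC)c(OC)c(OC)c2OC)o1 | intermediate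
8 | 4-oxo-6-(2,3,4,5-tetramethoxyphenyl)-4H-pyran-2-carbonyl chloride | ClC(=O)c1cc(=O)cc(-c2cc(OC)c(OC)c(OC)c2OC)o1 | intermediate
9 | 2-(2-diazoacetyl)-6-(2,3,4,5-tetramethoxyphenyl)-4H-pyran-4-one | [N-]=[N+]=CC(=O)c1cc(=O)cc(-c2cc(OC)c(OC)c(OC)c2OC)o1 | intermediate
10 | chloroacetaldehyde dimethyl acetal (2-chloro-1,1-dimethoxyethane) | COC(CCl)OC | starting material
11 | sodium methoxyethynide | [Na+].[C-]#COC | intermediate
12 | methoxyacetylene (methoxyethyne) | COC#C | intermediate
13 | 2-(2-oxoethenyl)-6-(2,3,4,5-tetramethoxyphenyl)-4H-pyran-4-one | O=C=Cc1cc(=O)cc(-c2cc(OC)c(OC)c(OC)c2OC)o1 | intermediate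
14 | 3-methoxy-4-[4-oxo-6-(2,3,4,5-tetramethoxyphenyl)-4H-pyran-2-yl]cyclobut-2-en-1-one (racemic) | COC1=CC(=O)C1c1cc(=O)cc(-c2cc(OC)c(OC)c(OC)c2OC)o1 | intermediate
15 | 2-[(1E)-2-methoxy-4-oxobuta-1,3-dien-1-yl]-6-(2,3,4,5-tetramethoxyphenyl)-4H-pyran-4-one | O=C=C/C(OC)=C\c1cc(=O)cc(-c2cc(OC)c(OC)c(OC)c2OC)o1 | intermediate
16 | 5-hydroxy-7-methoxy-2-(2,3,4,5-tetramethoxyphenyl)-4H-chromen-4-one | COc1cc(O)c2c(=O)cc(-c3cc(OC)c(OC)c(OC)c3OC)oc2c1 | intermediate
17 | potassium 5-hydroxy-7-methoxy-4-oxo-2-(2,3,4,5-tetramethoxyphenyl)-4H-chromen-8-yl sulfate | COc1cc(O)c2c(=O)cc(-c3cc(OC)c(OC)c(OC)c3OC)oc2c1OS(=O)(=O)[O-].[K+] | intermediate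
18 | 5,8-dihydroxy-7-methoxy-2-(2,3,4,5-tetramethoxyphenyl)-4H-chromen-4-one | COc1cc(O)c2c(=O)cc(-c3cc(OC)c(OC)c(OC)c3OC)oc2c1O | intermediate
19 | 5-hydroxy-7,8-dimethoxy-2-(2,3,4,5-tetramethoxyphenyl)-4H-chromen-4-one | COc1cc(-c2cc(=O)c3c(O)cc(OC)c(OC)c3o2)c(OC)c(OC)c1OC | target

## Step count and least certain steps

Total: 8 steps. Longest linear sequence: 7 steps (steps 1, 2, 3, 4, 6, 7, 8). Step 5 is a one-step side branch that supplies 12.

Step 6 (key step, new substrate class).
- Risk: the electron-poor pyranonyl group may migrate slowly, so the keto carbene is diverted into addition to the alkyne or insertion. The aldoketene may dimerise before it meets 12. The pyranone chromophore may be degraded by the light. The six-electron closure may stall because it costs the pyranone its cyclic conjugation, leaving the dienylketene to oligomerise. The ynol ether may polymerise on heating.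
- Fallback (known chemistry): set out from 1. Vilsmeier–Haack formylation (POCl3, DMF) should give 2,3,4,5-tetramethoxybenzaldehyde F1. Claisen–Schmidt condensation of F1 with purchased 1-(2-hydroxy-4,6-dimethoxyphenyl)ethan-1-one (KOH, EtOH) should give the 2'-hydroxychalcone F2. Oxidative cyclisation with catalytic I2 in DMSO at 130 °C should give the 5,7-dimethoxyflavone F3. BCl3 in CH2Cl2 at −78 to 0 °C should remove only the methyl of the C5 ether, which sits in a six-membered chelate with the C4 carbonyl. The route is rejoined at 16.

Step 7 (Elbs oxidation).
- Risk: incomplete conversion, because persulfate is also consumed by the quinol it produces; over-oxidation to the quinone and dark polymeric material; opening of the pyranone ring in alkali; and acid-induced ring opening and reclosure to the 5,6-dioxygenated isomer during sulfate hydrolysis.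
- Fallback: set out from 16. Methylation of the chelated hydroxyl under forcing conditions (MeI, K2CO3, DMF, 60 °C) should give the 5,7-dimethoxyflavone F4, the same structure as F3. NBS in DMF should brominate C8, the preferred site in 5,7-dimethoxyflavones, to give the 8-bromide F5. Any bromination at C6' of ring B would have to be watched for. Ullmann-type methoxylation (NaOMe, CuBr, MeOH–DMF, 110 °C) should give the 5,7,8-trimethoxyflavone F6. BCl3 then frees the 5-hydroxyl. The route is rejoined at 19, and step 8 is not needed.

Step 4 (diazo ketone).
- Risk: 1,3-dipolar cycloaddition of diazomethane to the doubly activated C2=C3 bond of the pyranone, and O-methylation of the pyranone carbonyl if HCl is still present.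
- Fallback: set out from 3. Its dianion (LiN(iPr)2, 2.2 equiv, THF, −78 °C) is acylated at the terminal carbon with purchased methyl 2,2-dimethoxypropanoate to give the triketone ketal F7. Aqueous HCl in AcOH should close the pyranone and hydrolyse the ketal to the 2-acetyl-4-pyranone F8. Enolisation with LiN(SiMe3)2 and trifluoroacetylation with CF3CO2CH2CF3 gives the trifluoroacetyl diketone F9, used crude. Detrifluoroacetylative diazo transfer (MsN3, Et3N, H2O, MeCN) should then give the diazo ketone without diazomethane. The route is rejoined at 9.

Step 8 (selective methylation).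
- Risk: loss of selectivity, with both hydroxyls alkylated, or oxidation of the quinol by air under basic conditions before it is alkylated.
- Fallback: set out from 18. Exhaustive methylation (excess Me2SO4, K2CO3, DMF, 60 °C) should give the 5,7,8-trimethoxyflavone F10, the same structure as F6. Chelation-controlled demethylation with BCl3 (CH2Cl2, −78 to 0 °C) then frees only the 5-hydroxyl. The route is rejoined at 19.

## Further compounds

F1 | step 6 | 2,3,4,5-tetramethoxybenzaldehyde | COc1cc(C=O)c(OC)c(OC)c1OC
F2 | step 6 | (2E)-1-(2-hydroxy-4,6-dimethoxyphenyl)-3-(2,3,4,5-tetramethoxyphenyl)prop-2-en-1-one | COc1cc(O)c(C(=O)/C=C/c2cc(OC)c(OC)c(OC)c2OC)c(OC)c1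
F3 | step 6 | 5,7-dimethoxy-2-(2,3,4,5-tetramethoxyphenyl)-4H-chromen-4-one | COc1cc(OC)c2c(=O)cc(-c3cc(OC)c(OC)c(OC)c3OC)oc2c1
F4 | step 7 | 5,7-dimethoxy-2-(2,3,4,5-tetramethoxyphenyl)-4H-chromen-4-one | COc1cc(OC)c2c(=O)cc(-c3cc(OC)c(OC)c(OC)c3OC)oc2c1
F5 | step 7 | 8-bromo-5,7-dimethoxy-2-(2,3,4,5-tetramethoxyphenyl)-4H-chromen-4-one | COc1cc(OC)c2c(=O)cc(-c3cc(OC)c(OC)c(OC)c3OC)oc2c1Br
F6 | step 7 | 5,7,8-trimethoxy-2-(2,3,4,5-tetramethoxyphenyl)-4H-chromen-4-one | COc1cc(OC)c2c(=O)cc(-c3cc(OC)c(OC)c(OC)c3OC)oc2c1OC
F7 | step 4 | 6,6-dimethoxy-1-(2,3,4,5-tetramethoxyphenyl)heptane-1,3,5-trione | COc1cc(C(=O)CC(=O)CC(=O)C(C)(OC)OC)c(OC)c(OC)c1OC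
F8 | step 4 | 2-acetyl-6-(2,3,4,5-tetramethoxyphenyl)-4H-pyran-4-one | CC(=O)c1cc(=O)cc(-c2cc(OC)c(OC)c(OC)c2OC)o1
F9 | step 4 | 4,4,4-trifluoro-1-[4-oxo-6-(2,3,4,5-tetramethoxyphenyl)-4H-pyran-2-yl]butane-1,3-dione | COc1cc(-c2cc(=O)cc(C(=O)CC(=O)C(F)(F)F)o2)c(OC)c(OC)c1OC
F10 | step 8 | 5,7,8-trimethoxy-2-(2,3,4,5-tetramethoxyphenyl)-4H-chromen-4-one | COc1cc(OC)c2c(=O)cc(-c3cc(OC)c(OC)c(OC)c3OC)oc2c1OC
A1 | alternative 1 | 4-methoxy-6-[(3E)-2-oxo-4-(2,3,4,5-tetramethoxyphenyl)but-3-en-1-yl]-2H-pyran-2-one | COc1cc(CC(=O)/C=C/c2cc(OC)c(OC)c(OC)c2OC)oc(=O)c1
A2 | alternative 1 | (2E)-1-(2,6-dihydroxy-4-methoxyphenyl)-3-(2,3,4,5-tetramethoxyphenyl)prop-2-en-1-one | COc1cc(O)c(C(=O)/C=C/c2cc(OC)c(OC)c(OC)c2OC)c(O)c1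
A3 | alternative 2 | dimethyl squarate (3,4-dimethoxycyclobut-3-ene-1,2-dione) | COC1=C(OC)C(=O)C1=O
A4 | alternative 2 | 4-hydroxy-2,3-dimethoxy-4-[(E)-2-(5,7,8-trimethoxy-4-oxo-4H-chromen-2-yl)ethenyl]cyclobut-2-en-1-one (racemic) | COC1=C(OC)C(O)(/C=C/c2cc(=O)c3c(OC)cc(OC)c(OC)c3o2)C1=O
A5 | alternative 2 | 2-(2,5-dihydroxy-3,4-dimethoxyphenyl)-5,7,8-trimethoxy-4H-chromen-4-one | COc1cc(OC)c2c(=O)cc(-c3cc(O)c(OC)c(OC)c3O)oc2c1OC
A6 | alternative 3 | 3,5-dimethoxy-2-(trimethylsilyl)phenyl trifluoromethanesulfonate | COc1cc(OC)c([Si](C)(C)C)c(OS(=O)(=O)C(F)(F)F)c1
A7 | alternative 3 | 3,5-dimethoxybenzyne (1,2-didehydro-3,5-dimethoxybenzene) | COC1=CC(OC)=CC#C1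
A8 | alternative 3 | 3-(2,3,4,5-tetramethoxyphenyl)prop-2-ynoic acid | COc1cc(C#CC(=O)O)c(OC)c(OC)c1OC
A9 | alternative 3 | 5,7-dimethoxy-2-(2,3,4,5-tetramethoxyphenyl)-4H-chromen-4-one | COc1cc(OC)c2c(=O)cc(-c3cc(OC)c(OC)c(OC)c3OC)oc2c1
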